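## Structural features

The target is an achiral benzophenone: two benzene rings joined only through one carbonyl carbon, with no stereocentre, so no stereochemical relationship has to be set. Ring A (C1 to C6) carries the carbonyl on C1, a free hydroxyl on C2, chlorine on C3, methoxyls on C4 and C6 and hydrogen on C5. Ring B (C1' to C6') carries the carbonyl on C1', a methoxyl on C2', a free hydroxyl on C4' and a methyl on C6'. All four positions ortho to the carbonyl are substituted, so the ketone is twisted and hindered, hard to make by direct acylation and slow towards nucleophiles. Fragile points are the C3–Cl bond (hydrogenolysis), the methoxyls ortho to the carbonyl (Lewis-acid demethylation, and base-induced attack of the C2 oxygen on C2' to give a xanthone) and the two electron-rich rings (over-halogenation, oxidation). The real difficulty is regiochemical: three oxygens on ring A and two on ring B must be told apart, and one chlorine must go to C3 and not to C5 or ring B. The key step uses the adjacency of the acyl carbon on C1 and the hydroxyl on C2 of ring A: an ortho-hydroxyaryl ketone is the ring-opened form of a 3-aryl-1,2-benzisoxazole. Its two ring-forming bonds come from a nitrile oxide and an aryne, and the C6 methoxyl beside C1 polarises that aryne.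

## Logic of the disconnections

17 to 16: the O–CH2Ph bond on the C4' oxygen is cut. The C4' hydroxyl must stay masked while chlorine is placed on ring A, otherwise ring B would be the more reactive ring. The gain is that 16 has a single free phenol. The demand is a debenzylation that leaves C3–Cl and the ortho methoxyls untouched, hence a cold Lewis-acid cleavage with a cation scavenger and not hydrogenolysis.

16 to 15: the C3–Cl bond is cut. The C2 hydroxyl of 15 sits ortho to C3 and can direct an electrophile there. The gain is a chlorine-free ring A that derives from a simple 3,5-dimethoxy pattern. The demand is site selectivity for C3 over C5 and over C3'/C5' of ring B.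

15 to 13 (through 14): the carbonyl oxygen is exchanged for nitrogen and that nitrogen is joined to the C2 oxygen. The ortho-hydroxyaryl ketone is the retron of the benzisoxazole, which stores ketone and phenol in one robust ring. The gain is access to a cycloaddition that creates the hydroxyl/methoxyl difference on ring A by itself. The demand is reductive N–O cleavage that spares the benzyl ether, then hydrolysis of the hindered, hydrogen-bonded ketimine 14.

13 to 6 and 11 (through 12): the bond from ring A C1 to the future carbonyl carbon and the bond from ring A C2 to oxygen are cut. This splits the molecule into two halves of similar size. Ring A becomes the aryne 12 and ring B becomes the dipole 11. The demand is regiochemistry: oxygen must bond to the aryne carbon remote from the methoxyl, and the hindered dipole must be stable and still reactive.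

6 to 3 to 2 to 1: the O–S bond of the triflate, the C–Si bond (formed by a 1,3 shift from oxygen through 4 and 5) and the C–Br bond are cut in turn. This is the standard access to a 2-silylaryl triflate from an ortho-bromophenol and leads to a commercial phenol. The demand is bromination at C2 and not at C4, and low temperature in the lithiation.

11 to 10 to 9 to 8 to 7: the nitrile oxide is taken back to the oxime and the aldehyde, then the C2 O–CH3 and C4 O–CH2Ph bonds are cut. The aldehyde carbon is the future ketone carbon, and its hydrogen bond to the C2 hydroxyl of 7 differentiates the two hydroxyls. The demand is mono-benzylation of the non-chelated hydroxyl and an oxime oxidation that does not halogenate the ring.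

## Other disconnections considered

Alternative 1: The cut goes through ring B at C1'–C2' and C5'–C6', giving the ring A ynone 1-[3-chloro-4,6-dimethoxy-2-(methoxymethoxy)phenyl]but-2-yn-1-one A1 and the diene 1,1-dimethoxy-3-(trimethylsilyloxy)buta-1,3-diene A2. In the forward step the nucleophilic CH2 terminus of A2 bonds to the methyl-bearing alkyne carbon and the acetal carbon bonds to the acyl-bearing carbon. Loss of one alkoxy group aromatises the adduct and desilylation gives A3, the C2 methoxymethyl ether of the target.
- In its favour: the 2'-methoxyl/4'-hydroxyl pattern is written into the diene, so ring B needs no protecting group. Chlorine is carried from the start, so there is no late chlorination. No nitrogen has to be removed. On these three points it is better than the chosen plan.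
- Against it: A1 requires a pre-chlorinated, fully differentiated ring A carbonyl compound, so the regiochemical problems of ring A move to the beginning instead of being solved. A β-methyl ynone on a twisted di-ortho-substituted aryl group is a weakly activated, hindered dienophile. A2 is sensitive to heat and moisture, and open-chain Michael-type adducts can compete.
- Comparison: both key steps are cycloadditions that make two bonds and one ring. This one keeps every ring atom, whereas the chosen one discards nitrogen. Step count should be about equal, but the sequence is linear on ring A and less convergent.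

Alternative 2: The cut is the C1–C2 bond of ring A. Mg(OMe)2 in methanol opens the pyranone 6-{2-[4-(benzyloxy)-2-methoxy-6-methylphenyl]-2-oxoethyl}-4-hydroxy-2H-pyran-2-one A4 to the triketo ester methyl 7-[4-(benzyloxy)-2-methoxy-6-methylphenyl]-3,5,7-trioxoheptanoate A5. Its C6 methylene then attacks the ester carbon in a Claisen condensation to give the acylphloroglucinol [4-(benzyloxy)-2-methoxy-6-methylphenyl](2,4,6-trihydroxyphenyl)methanone A6.
- In its favour: the closure is biomimetic, and on a symmetrical phloroglucinol the acyl position is unambiguous, so ring construction has no regiochemical risk; this is better than the chosen key step. The hindered aryl ketone also disfavours the competing aldol mode.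
- Against it: A6 has three free hydroxyls on ring A and needs a selective double methylation that leaves one chelated hydroxyl. That only brings it to 15, so the late chlorination and debenzylation are the same as in the chosen plan (equal there). A4 must be made by acylating a pyranone dianion with a di-ortho-substituted aroyl donor, which is slow. Polyketo esters such as A5 re-close to pyranones easily.
- Comparison: one C–C bond is formed by chelation-controlled condensation, against two bonds by cycloaddition. Step count is similar or slightly higher and convergence is lower.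

Alternative 3: The cuts are the C1'–carbonyl bond and the C6'–CH2 bond. The aryne from 5-(benzyloxy)-3-methoxy-2-(trimethylsilyl)phenyl trifluoromethanesulfonate A8 and CsF inserts into the C(=O)–CH2 bond of the β-ketoester methyl 3-[2-(benzyloxy)-3-chloro-4,6-dimethoxyphenyl]-3-oxopropanoate A7. The product is methyl 2-[5-(benzyloxy)-2-[2-(benzyloxy)-3-chloro-4,6-dimethoxybenzoyl]-3-methoxyphenyl]acetate A9.
- In its favour: the diaryl ketone bond is made directly, with no imine to hydrolyse. Chlorine and the ring A pattern are pre-set, which is better than the chosen plan. The same methoxyl-directed aryne polarisation controls regiochemistry (equal in principle), and the first bond forms at the unhindered distal carbon before the acyl group is delivered intramolecularly, arguably a steric advantage.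
- Against it: A9 carries CH2CO2Me where the target has a methyl, so ester hydrolysis and a non-trivial decarboxylation of an ortho-aroyl arylacetic acid are needed, with enol-lactone formation as a side path. Two benzyl ethers must be removed beside the aryl chloride. The aryl anion must add to a ketone flanked by two ortho groups, so simple α-arylation may win. A7 and A8 each need several steps.
- Comparison: mechanistically elegant, but clearly longer than the chosen plan and with a weaker end-game.

Key step: step 8

Remarks on the chemistry:
- Mapping the benzisoxazole 13 onto ring A gives C3a = C1, C7a = C2, C7 = C3, C6 = C4, C5 = C5 and C4 = C6. With this mapping the structures of 6, 11, 13 and 17 are mutually consistent and none needed correction.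
- Nitrile oxide 11 is assumed stable enough to be isolated by extraction and used the same day, as di-ortho-substituted aryl nitrile oxides generally are.
- Three design choices go beyond the simplest plan: NaHCO3 as the weak base for mono-benzylation, PhI(OAc)2 instead of a chlorinating agent for the oxime oxidation, and pentamethylbenzene as scavenger in the last step.

## Route

Step 1
Reactants: 1 3,5-dimethoxyphenol
Product: 2 2-bromo-3,5-dimethoxyphenol
Conditions: NBS (1.0 equiv), CH2Cl2, −78 °C to rt
Reagents that add atoms: N-bromosuccinimide, O=C1CCC(=O)N1Br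
Why: Electrophilic aromatic bromination; in a non-polar solvent at low temperature the reagent is delivered through a hydrogen bond to the phenol, which should favour C2 (ortho to OH, para to a methoxyl) over the more crowded C4 between two methoxyls. The para isomer and any dibromide are removed by chromatography.

Step 2
Reactants: 2 2-bromo-3,5-dimethoxyphenol
Product: 3 (2-bromo-3,5-dimethoxyphenoxy)trimethylsilane
Conditions: HMDS, THF, 65 °C; evaporate, use crude
Reagents that add atoms: hexamethyldisilazane, C[Si](C)(C)N[Si](C)(C)C
Why: O-silylation of a phenol with a silazane; ammonia is the only by-product, so the moisture-sensitive silyl ether needs no aqueous work-up.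

Step 3
Reactants: 3 (2-bromo-3,5-dimethoxyphenoxy)trimethylsilane
Product: 6 3,5-dimethoxy-2-(trimethylsilyl)phenyl trifluoromethanesulfonate, via aryllithium 4 (not isolated), via lithium phenoxide 5 (not isolated)
Conditions: n-BuLi, THF, −100 to −78 °C; then Tf2O, −78 °C; Et3N-deactivated silica
Reagents that add atoms: trifluoromethanesulfonic anhydride, O=S(=O)(OS(=O)(=O)C(F)(F)F)C(F)(F)F
Why: Bromine–lithium exchange gives 4, which undergoes the retro-Brook 1,3 shift of silicon from oxygen to carbon to give 5; O-sulfonylation then gives the 2-silylaryl triflate. The silyl group on this electron-rich ring is acid-labile, hence the buffered purification.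

Step 4
Reactants: 7 2,4-dihydroxy-6-methylbenzaldehyde
Product: 8 4-(benzyloxy)-2-hydroxy-6-methylbenzaldehyde
Conditions: BnBr (1.05 equiv), NaHCO3, MeCN, 80 °C
Reagents that add atoms: benzyl bromide, BrCc1ccccc1
Why: Williamson etherification; the C2 hydroxyl is held in a hydrogen bond to the aldehyde and is less nucleophilic, so the weak base should alkylate only the C4 hydroxyl.

Step 5
Reactants: 8 4-(benzyloxy)-2-hydroxy-6-methylbenzaldehyde
Product: 9 4-(benzyloxy)-2-methoxy-6-methylbenzaldehyde
Conditions: MeI, K2CO3, DMF, rt
Reagents that add atoms: iodomethane, CI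
Why: Williamson methylation of the remaining chelated phenol under the stronger base and solvent it requires.

Step 6
Reactants: 9 4-(benzyloxy)-2-methoxy-6-methylbenzaldehyde
Product: 10 (E)-4-(benzyloxy)-2-methoxy-6-methylbenzaldehyde oxime
Conditions: NH2OH·HCl, NaOAc, EtOH/H2O, 60 °C
Reagents that add atoms: hydroxylamine hydrochloride, NO.Cl
Why: Condensation of an aldehyde with hydroxylamine; the E oxime (aryl and OH anti) is the thermodynamic isomer, and the geometry is lost in the next step anyway.

Step 7
Reactants: 10 (E)-4-(benzyloxy)-2-methoxy-6-methylbenzaldehyde oxime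
Product: 11 4-(benzyloxy)-2-methoxy-6-methylbenzonitrile oxide
Conditions: PhI(OAc)2 (1.1 equiv), TFA (cat.), MeOH, 0 °C; NaHCO3 wash, use the same day
Reagents that add atoms: none
Why: Oxidative dehydrogenation of an aldoxime by a trivalent iodine reagent (ligand exchange at iodine, then loss of iodobenzene); no halogenating agent is present, so the electron-rich ring is not chlorinated. The two ortho substituents block dimerisation to the furoxan.

Step 8
Reactants: 6 3,5-dimethoxy-2-(trimethylsilyl)phenyl trifluoromethanesulfonate; 11 4-(benzyloxy)-2-methoxy-6-methylbenzonitrile oxide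
Product: 13 3-[4-(benzyloxy)-2-methoxy-6-methylphenyl]-4,6-dimethoxy-1,2-benzisoxazole, via 3,5-dimethoxybenzyne 12 (not isolated)
Conditions: CsF (3 equiv), MeCN, rt; 6 (1.5 equiv) added slowly
Reagents that add atoms: none
Why: Fluoride attacks the silicon of 6 and the resulting aryl anion expels triflate to give aryne 12, whose strained triple bond is the electrophilic two-atom partner for nitrile oxide 11 in a 1,3-dipolar [3+2] cycloaddition. The closest known reaction type is the cycloaddition of nitrile oxides with arynes from 2-silylaryl triflates, which gives 3-aryl-1,2-benzisoxazoles. The pathway is asynchronous: the nucleophilic oxygen terminus bonds first to the aryne carbon remote from the neighbouring methoxyl (the future C2 of ring A), because the inductively withdrawing methoxyl distorts the aryne so that this carbon is the more electrophilic one and the developing negative charge sits next to the C–O bond. The carbon terminus then bonds to the aryne carbon beside the methoxyl (the future C1 of ring A). The five-membered isoxazole ring is thus closed by intermolecular [3+2] annulation, three atoms (C, N, O) from 11 and two from 12, with the C–C bond as the ring-closing bond. No stereocentre is formed. The selectivity needed is regiochemical and is secured electronically by the methoxyl beside the triple bond, while the linear C≡N–O unit holds the bulky aryl group away from that methoxyl in the transition state and so limits the opposing steric pressure. The ortho substituents of 11 suppress furoxan formation, so the dipole can wait for slowly generated aryne, and slow addition of a moderate excess of 6 should keep aryne self-reaction low.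

Step 9
Reactants: 13 3-[4-(benzyloxy)-2-methoxy-6-methylphenyl]-4,6-dimethoxy-1,2-benzisoxazole
Product: 15 [4-(benzyloxy)-2-methoxy-6-methylphenyl](2-hydroxy-4,6-dimethoxyphenyl)methanone, via ketimine 14 (not isolated)
Conditions: Mo(CO)6, MeCN/H2O, 80 °C; then 2 M HCl, THF, 60 °C
Reagents that add atoms: water, O
Why: Zerovalent molybdenum inserts into the weak N–O bond and water supplies the protons (reductive N–O cleavage of an isoxazole), giving the hydrogen-bonded ketimine 14; acid hydrolysis then exchanges NH for O. The benzyl ether and the methoxyls are inert to both stages.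

Step 10
Reactants: 15 [4-(benzyloxy)-2-methoxy-6-methylphenyl](2-hydroxy-4,6-dimethoxyphenyl)methanone
Product: 16 [4-(benzyloxy)-2-methoxy-6-methylphenyl](3-chloro-2-hydroxy-4,6-dimethoxyphenyl)methanone
Conditions: SO2Cl2 (1.05 equiv), 2,2,6,6-tetramethylpiperidine (10 mol%), toluene, 0 °C to rt
Reagents that add atoms: sulfuryl chloride, O=S(=O)(Cl)Cl
Why: Amine-catalysed ortho-chlorination of a phenol: the N-chloroammonium species formed from the amine hydrogen-bonds to the phenol and delivers chlorine to the adjacent carbon. C3 is the only open position ortho to the single free hydroxyl, and ring B has no free hydroxyl; one equivalent of reagent limits over-chlorination.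

Step 11
Reactants: 16 [4-(benzyloxy)-2-methoxy-6-methylphenyl](3-chloro-2-hydroxy-4,6-dimethoxyphenyl)methanone
Product: 17 (3-chloro-2-hydroxy-4,6-dimethoxyphenyl)(4-hydroxy-2-methoxy-6-methylphenyl)methanone
Conditions: BCl3, pentamethylbenzene, CH2Cl2, −78 °C; MeOH quench
Reagents that add atoms: none
Why: Lewis-acid cleavage of an aryl benzyl ether with a non-basic arene as benzyl cation scavenger; at −78 °C the methyl ethers and the C–Cl bond should be spared. Hydrogenolysis is avoided because of the aryl chloride.

## Compound list

1 | 3,5-dimethoxyphenol | COc1cc(O)cc(OC)c1 | starting material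
2 | 2-bromo-3,5-dimethoxyphenol | COc1cc(O)c(Br)c(OC)c1 | intermediate
3 | (2-bromo-3,5-dimethoxyphenoxy)trimethylsilane | COc1cc(O[Si](C)(C)C)c(Br)c(OC)c1 | intermediate
4 | [2,4-dimethoxy-6-(trimethylsilyloxy)phenyl]lithium | [Li]c1c(OC)cc(OC)cc1O[Si](C)(C)C | intermediate (not isolated)
5 | lithium 3,5-dimethoxy-2-(trimethylsilyl)phenoxide | [Li+].[O-]c1cc(OC)cc(OC)c1[Si](C)(C)C | intermediate (not isolated)
6 | 3,5-dimethoxy-2-(trimethylsilyl)phenyl trifluoromethanesulfonate | COc1cc(OC)c([Si](C)(C)C)c(OS(=O)(=O)C(F)(F)F)c1 | intermediate
7 | 2,4-dihydroxy-6-methylbenzaldehyde | Cc1cc(O)cc(O)c1C=O | starting material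
8 | 4-(benzyloxy)-2-hydroxy-6-methylbenzaldehyde | Cc1cc(OCc2ccccc2)cc(O)c1C=O | intermediate
9 | 4-(benzyloxy)-2-methoxy-6-methylbenzaldehyde | Cc1cc(OCc2ccccc2)cc(OC)c1C=O | intermediate
10 | (E)-4-(benzyloxy)-2-methoxy-6-methylbenzaldehyde oxime | Cc1cc(OCc2ccccc2)cc(OC)c1/C=N/O | intermediate
11 | 4-(benzyloxy)-2-methoxy-6-methylbenzonitrile oxide | Cc1cc(OCc2ccccc2)cc(OC)c1C#[N+][O-] | intermediate
12 | 3,5-dimethoxybenzyne (1,2-didehydro-3,5-dimethoxybenzene) | COC1=CC(OC)=CC#C1 | intermediate (not isolated)
13 | 3-[4-(benzyloxy)-2-methoxy-6-methylphenyl]-4,6-dimethoxy-1,2-benzisoxazole | COc1cc(OC)c2c(-c3c(C)cc(OCc4ccccc4)cc3OC)noc2c1 | intermediate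
14 | 2-{[4-(benzyloxy)-2-methoxy-6-methylphenyl](imino)methyl}-3,5-dimethoxyphenol | COc1cc(O)c(C(=N)c2c(C)cc(OCc3ccccc3)cc2OC)c(OC)c1 | intermediate (not isolated)
15 | [4-(benzyloxy)-2-methoxy-6-methylphenyl](2-hydroxy-4,6-dimethoxyphenyl)methanone | COc1cc(O)c(C(=O)c2c(C)cc(OCc3ccccc3)cc2OC)c(OC)c1 | intermediate
16 | [4-(benzyloxy)-2-methoxy-6-methylphenyl](3-chloro-2-hydroxy-4,6-dimethoxyphenyl)methanone | COc1cc(OC)c(C(=O)c2c(C)cc(OCc3ccccc3)cc2OC)c(O)c1Cl | intermediate
17 | (3-chloro-2-hydroxy-4,6-dimethoxyphenyl)(4-hydroxy-2-methoxy-6-methylphenyl)methanone | COc1cc(OC)c(C(=O)c2c(C)cc(O)cc2OC)c(O)c1Cl | target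

## Step count and least certain steps

Total: 11 steps. Longest linear sequence: 8 steps (steps 4, 5, 6, 7, 8, 9, 10, 11); the other branch (steps 1 to 3) joins at step 8.

**Step 8 (key step).** The bond-forming orientation may invert, with oxygen going to the carbon beside the methoxyl, if the bulk of the di-ortho-substituted aryl group outweighs the electronic bias. The cycloaddition may also be slow enough for the aryne to be consumed by self-reaction. The fallback sets out from 9 and 1 and comes back at 15. Aldehyde 9 is oxidised (NaClO2, NaH2PO4, 2-methyl-2-butene, t-BuOH/H2O) to 4-(benzyloxy)-2-methoxy-6-methylbenzoic acid F1. F1 is esterified with 1 (DCC, DMAP, CH2Cl2) to 3,5-dimethoxyphenyl 4-(benzyloxy)-2-methoxy-6-methylbenzoate F2. A photo-Fries rearrangement (254 nm, MeCN) then moves the aroyl group to the carbon ortho to the phenol oxygen to give 15; both ortho positions are equivalent and the para-migration isomer is removed by chromatography.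

**Step 10.** Site selectivity may be lost, with chlorination at C5 of ring A, at C3'/C5' of ring B, or twice. All these positions are activated by two or three oxygens, and the directing C2 hydroxyl is tied up in its hydrogen bond to the ketone. The fallback sets out from 13 and comes back at 16. The benzisoxazole is chlorinated with N-chlorosuccinimide in MeCN. By analogy with other 4,6-dioxygenated benzo-fused heterocycles, attack should go to C7 (para to the C4 methoxyl, ortho to the C6 methoxyl, less crowded than C5) and give 3-[4-(benzyloxy)-2-methoxy-6-methylphenyl]-7-chloro-4,6-dimethoxy-1,2-benzisoxazole F3. Mo(CO)6 in MeCN/H2O then gives 2-{[4-(benzyloxy)-2-methoxy-6-methylphenyl](imino)methyl}-6-chloro-3,5-dimethoxyphenol F4, which is hydrolysed with aqueous HCl to 16.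

**Step 9.** Hydrolysis of ketimine 14 may stall. The imine carbon is shielded on both faces by the ortho groups of the twisted ring B, and the protonated imine is stabilised by the electron-rich ring A and its hydrogen bond. Forcing acid would then start to cleave the benzyl ether or the aryl–carbonyl bond. The fallback avoids nitrogen altogether; it sets out from 2 and 9 and comes back at 15.
- Phenol 2 is protected (MOMCl, i-Pr2NEt, CH2Cl2) as 2-bromo-1,5-dimethoxy-3-(methoxymethoxy)benzene F5.
- Bromine–lithium exchange (n-BuLi, THF, −78 °C) gives [2,4-dimethoxy-6-(methoxymethoxy)phenyl]lithium F6.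
- Addition of F6 to aldehyde 9 gives racemic [4-(benzyloxy)-2-methoxy-6-methylphenyl][2,4-dimethoxy-6-(methoxymethoxy)phenyl]methanol F7.
- Oxidation with Dess–Martin periodinane (NaHCO3 buffer, CH2Cl2) gives [4-(benzyloxy)-2-methoxy-6-methylphenyl][2,4-dimethoxy-6-(methoxymethoxy)phenyl]methanone F8.
- HCl in MeOH removes the acetal to give 15.

**Step 11.** Chemoselectivity may be lost: the boron Lewis acid, chelated at the carbonyl, may also cleave the C6 or C2' methoxyl if the temperature rises, or the benzyl cation may re-alkylate a ring. The fallback removes benzyl before chlorine is present; it sets out from 15 and ends at 17.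
- Hydrogenolysis (H2, Pd/C, EtOAc) gives (2-hydroxy-4,6-dimethoxyphenyl)(4-hydroxy-2-methoxy-6-methylphenyl)methanone F9.
- Ac2O/pyridine at 0 °C acylates only the non-chelated C4' hydroxyl to give 4-(2-hydroxy-4,6-dimethoxybenzoyl)-3-methoxy-5-methylphenyl acetate F10.
- The amine-catalysed SO2Cl2 chlorination, now with ring B deactivated, gives 4-(3-chloro-2-hydroxy-4,6-dimethoxybenzoyl)-3-methoxy-5-methylphenyl acetate F11.
- K2CO3 in MeOH at 0 °C releases 17.

**Step 1.** Bromination may go to the wrong position (C4, para to the hydroxyl) or occur twice. The fallback replaces electrophilic substitution by directed metalation; it sets out from 1 and comes back at 6.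
- i-PrNCO with catalytic Et3N gives 3,5-dimethoxyphenyl N-(propan-2-yl)carbamate F12.
- TMSOTf/TMEDA gives in the flask 3,5-dimethoxyphenyl N-(propan-2-yl)-N-(trimethylsilyl)carbamate F13.
- n-BuLi/TMEDA at −78 °C lithiates between the carbamate oxygen and a methoxyl to give the 2-lithio derivative F14.
- Me3SiCl gives 3,5-dimethoxy-2-(trimethylsilyl)phenyl N-(propan-2-yl)-N-(trimethylsilyl)carbamate F15, which loses the N-silyl group on aqueous work-up to give 3,5-dimethoxy-2-(trimethylsilyl)phenyl N-(propan-2-yl)carbamate F16.
- DBU and Et2NH in MeCN at 40 °C cleave the carbamate to 3,5-dimethoxy-2-(trimethylsilyl)phenol F17, which is trapped in the same flask with PhNTf2 to give 6.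

## Further compounds

F1 | step 8 | 4-(benzyloxy)-2-methoxy-6-methylbenzoic acid | Cc1cc(OCc2ccccc2)cc(OC)c1C(=O)O
F2 | step 8 | 3,5-dimethoxyphenyl 4-(benzyloxy)-2-methoxy-6-methylbenzoate | COc1cc(OC)cc(OC(=O)c2c(C)cc(OCc3ccccc3)cc2OC)c1
F3 | step 10 | 3-[4-(benzyloxy)-2-methoxy-6-methylphenyl]-7-chloro-4,6-dimethoxy-1,2-benzisoxazole | COc1cc(OC)c2c(-c3c(C)cc(OCc4ccccc4)cc3OC)noc2c1Cl
F4 | step 10 | 2-{[4-(benzyloxy)-2-methoxy-6-methylphenyl](imino)methyl}-6-chloro-3,5-dimethoxyphenol | COc1cc(OC)c(C(=N)c2c(C)cc(OCc3ccccc3)cc2OC)c(O)c1Cl
F5 | step 9 | 2-bromo-1,5-dimethoxy-3-(methoxymethoxy)benzene | COCOc1cc(OC)cc(OC)c1Br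
F6 | step 9 | [2,4-dimethoxy-6-(methoxymethoxy)phenyl]lithium | [Li]c1c(OC)cc(OC)cc1OCOC
F7 | step 9 | [4-(benzyloxy)-2-methoxy-6-methylphenyl][2,4-dimethoxy-6-(methoxymethoxy)phenyl]methanol (racemic) | COCOc1cc(OC)cc(OC)c1C(O)c1c(C)cc(OCc2ccccc2)cc1OC
F8 | step 9 | [4-(benzyloxy)-2-methoxy-6-methylphenyl][2,4-dimethoxy-6-(methoxymethoxy)phenyl]methanone | COCOc1cc(OC)cc(OC)c1C(=O)c1c(C)cc(OCc2ccccc2)cc1OC
F9 | step 11 | (2-hydroxy-4,6-dimethoxyphenyl)(4-hydroxy-2-methoxy-6-methylphenyl)methanone | COc1cc(O)c(C(=O)c2c(C)cc(O)cc2OC)c(OC)c1
F10 | step 11 | 4-(2-hydroxy-4,6-dimethoxybenzoyl)-3-methoxy-5-methylphenyl acetate | COc1cc(O)c(C(=O)c2c(C)cc(OC(C)=O)cc2OC)c(OC)c1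
F11 | step 11 | 4-(3-chloro-2-hydroxy-4,6-dimethoxybenzoyl)-3-methoxy-5-methylphenyl acetate | COc1cc(OC)c(C(=O)c2c(C)cc(OC(C)=O)cc2OC)c(O)c1Cl
F12 | step 1 | 3,5-dimethoxyphenyl N-(propan-2-yl)carbamate | CC(C)NC(=O)Oc1cc(OC)cc(OC)c1
F13 | step 1 | 3,5-dimethoxyphenyl N-(propan-2-yl)-N-(trimethylsilyl)carbamate | CC(C)N(C(=O)Oc1cc(OC)cc(OC)c1)[Si](C)(C)C
F14 | step 1 | 2-lithio-3,5-dimethoxyphenyl N-(propan-2-yl)-N-(trimethylsilyl)carbamate | CC(C)N(C(=O)Oc1cc(OC)cc(OC)c1[Li])[Si](C)(C)C
F15 | step 1 | 3,5-dimethoxy-2-(trimethylsilyl)phenyl N-(propan-2-yl)-N-(trimethylsilyl)carbamate | CC(C)N(C(=O)Oc1cc(OC)cc(OC)c1[Si](C)(C)C)[Si](C)(C)C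
F16 | step 1 | 3,5-dimethoxy-2-(trimethylsilyl)phenyl N-(propan-2-yl)carbamate | CC(C)NC(=O)Oc1cc(OC)cc(OC)c1[Si](C)(C)C
F17 | step 1 | 3,5-dimethoxy-2-(trimethylsilyl)phenol | COc1cc(O)c([Si](C)(C)C)c(OC)c1
A1 | alternative 1 | 1-[3-chloro-4,6-dimethoxy-2-(methoxymethoxy)phenyl]but-2-yn-1-one | CC#CC(=O)c1c(OC)cc(OC)c(Cl)c1OCOC
A2 | alternative 1 | 1,1-dimethoxy-3-(trimethylsilyloxy)buta-1,3-diene | COC(OC)=CC(=C)O[Si](C)(C)C
A3 | alternative 1 | [3-chloro-4,6-dimethoxy-2-(methoxymethoxy)phenyl](4-hydroxy-2-methoxy-6-methylphenyl)methanone | COCOc1c(Cl)c(OC)cc(OC)c1C(=O)c1c(C)cc(O)cc1OC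
A4 | alternative 2 | 6-{2-[4-(benzyloxy)-2-methoxy-6-methylphenyl]-2-oxoethyl}-4-hydroxy-2H-pyran-2-one | O=C1C=C(O)C=C(CC(=O)c2c(C)cc(OCc3ccccc3)cc2OC)O1
A5 | alternative 2 | methyl 7-[4-(benzyloxy)-2-methoxy-6-methylphenyl]-3,5,7-trioxoheptanoate | COC(=O)CC(=O)CC(=O)CC(=O)c1c(C)cc(OCc2ccccc2)cc1OC
A6 | alternative 2 | [4-(benzyloxy)-2-methoxy-6-methylphenyl](2,4,6-trihydroxyphenyl)methanone | Oc1cc(O)c(C(=O)c2c(C)cc(OCc3ccccc3)cc2OC)c(O)c1
A7 | alternative 3 | methyl 3-[2-(benzyloxy)-3-chloro-4,6-dimethoxyphenyl]-3-oxopropanoate | COC(=O)CC(=O)c1c(OC)cc(OC)c(Cl)c1OCc1ccccc1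
A8 | alternative 3 | 5-(benzyloxy)-3-methoxy-2-(trimethylsilyl)phenyl trifluoromethanesulfonate | COc1cc(OCc2ccccc2)cc(OS(=O)(=O)C(F)(F)F)c1[Si](C)(C)C
A9 | alternative 3 | methyl 2-[5-(benzyloxy)-2-[2-(benzyloxy)-3-chloro-4,6-dimethoxybenzoyl]-3-methoxyphenyl]acetate | COC(=O)Cc1cc(OCc2ccccc2)cc(OC)c1C(=O)c1c(OC)cc(OC)c(Cl)c1OCc1ccccc1
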